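## Retrosynthetic overview

1. Feature, in benzofuran numbering: O1–C7a–C3a–C3 (the phenol oxygen, two carbons of ring A, and the benzylic carbon carrying ring C) is a latent ortho-quinone methide. C2 is the one carbon bridging its termini O1 and C3, so the heterocycle is cut as 4 + 1.
2. cis C2–H ⇒ C2–CO2H. The carboxyl group that stabilises the one-carbon ylide stays on as a traceless handle: it makes C2 nucleophilic for the C2–ring B bond (enolate arylation), then leaves as CO2 so that hydrogen enters anti to ring C.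
3. C2–C3 and O1–C2 ⇒ a quinone methide (from a 2-[aryl(tosyl)methyl]phenol) plus the cinchona ammonium ylide of tert-butyl bromoacetate. This step fixes C3.
4. C3–ring C ⇒ aryllithium plus salicylaldehyde. C3–C3a ⇒ Vilsmeier–Haack formylation of dihydroresveratrol, which already holds rings A and D and the ethyl bridge.
5. Ring order: benzene rings A–D are bought, and the dihydrofuran is the only ring made, in the annulation.

Key step: step 8

Notation: TBS = tert-butyldimethylsilyl. Ring A = benzo ring, ring B = aryl on C2, ring C = aryl on C3, ring D = aryl at the end of the C4 ethyl chain.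

The route is written for the cinchona ammonium salt that induces the (3R) series on this C4-substituted quinone methide. The sense is to be checked on the first batch. The pseudoenantiomeric quinidine- and quinine-derived salts are made by the same two steps.

## Route

Step 1
Reactants: 1 dihydroresveratrol
Product: 3 2,4-dihydroxy-6-[2-(4-hydroxyphenyl)ethyl]benzaldehyde, via iminium chloride 2 (not isolated)
Conditions: POCl3 (1.5 equiv), DMF (3 equiv), MeCN, 0 °C → rt; then H2O, 50 °C
Reagents that add atoms: N,N-dimethylformamide CN(C)C=O; water O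
Why: Vilsmeier–Haack formylation; the resorcinol ring A is far more nucleophilic than the monophenol ring D and, as with other 5-alkylresorcinols, should be attacked next to the chain (para to one hydroxyl, ortho to the other) rather than between the two hydroxyls, and hydrolysis of 2 gives the aldehyde.

Step 2
Reactants: 3 2,4-dihydroxy-6-[2-(4-hydroxyphenyl)ethyl]benzaldehyde
Product: 4 4-(TBSO)-2-hydroxy-6-{2-[4-(TBSO)phenyl]ethyl}benzaldehyde
Conditions: TBSCl (2.1 equiv), imidazole (3 equiv), CH2Cl2/DMF 10:1, 0 °C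
Reagents that add atoms: tert-butyldimethylsilyl chloride CC(C)(C)[Si](C)(C)Cl
Why: Chemoselective O-silylation; the hydroxyl ortho to the formyl group is held in a strong intramolecular hydrogen bond and is flanked by the carbonyl, so two equivalents of silyl chloride should take only the para hydroxyl of ring A and the ring D phenol.

Step 3
Reactants: 5 5-bromoresorcinol
Product: 6 1-bromo-3,5-bis(TBSO)benzene
Conditions: TBSCl (2.3 equiv), imidazole (4 equiv), DMF, rt
Reagents that add atoms: tert-butyldimethylsilyl chloride CC(C)(C)[Si](C)(C)Cl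
Why: Standard imidazole-promoted silylation of two unhindered phenols, giving a ring C bromide free of acidic protons for the metalation.

Step 4
Reactants: 6 1-bromo-3,5-bis(TBSO)benzene; 4 4-(TBSO)-2-hydroxy-6-{2-[4-(TBSO)phenyl]ethyl}benzaldehyde
Product: 8 racemic 2-{[3,5-bis(TBSO)phenyl](hydroxy)methyl}-5-(TBSO)-3-{2-[4-(TBSO)phenyl]ethyl}phenol, via aryllithium 7 (not isolated)
Conditions: 6 (2.3 equiv), n-BuLi (2.2 equiv), THF, −78 °C; then 4, −78 → −20 °C; aq NH4Cl; used crude
Reagents that add atoms: none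
Why: Bromine–lithium exchange and 1,2-addition to the aldehyde; the first equivalent of 7 only deprotonates the phenol, the meta silyloxy groups cannot migrate to the carbanion, and the new carbinol centre forms as a racemate, which is harmless because step 8 erases it.

Step 5
Reactants: 8 racemic benzhydrol
Product: 9 racemic 2-{[3,5-bis(TBSO)phenyl](4-methylphenylsulfonyl)methyl}-5-(TBSO)-3-{2-[4-(TBSO)phenyl]ethyl}phenol
Conditions: p-TolSO2H (1.5 equiv, freshly liberated from p-TolSO2Na), CH2Cl2, rt
Reagents that add atoms: p-toluenesulfinic acid Cc1ccc(cc1)S(=O)O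
Why: SN1-type exchange of the benzhydrol hydroxyl; the ortho hydroxyl and para silyloxy groups make ionisation easy under the mild acidity of the sulfinic acid, which aryl silyl ethers tolerate, and S-attack of the sulfinate gives the stable sulfone.

Step 6
Reactants: 10 quinidine or quinine
Product: 11 9-O-methylquinidine or 9-O-methylquinine
Conditions: NaH (1.2 equiv), DMF, 0 °C; MeI (1.05 equiv), 0 °C → rt
Reagents that add atoms: iodomethane CI
Why: Williamson etherification; the preformed alkoxide outcompetes the quinuclidine nitrogen for one equivalent of MeI, no stereocentre is touched, and capping removes a hydroxyl that could add to the quinone methide or lactonise onto the ester in step 8.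

Step 7
Reactants: 11 9-O-methylquinidine or 9-O-methylquinine; 12 tert-butyl bromoacetate
Product: 13 N-(2-tert-butoxy-2-oxoethyl)-9-O-methylquinidinium or -quininium bromide
Conditions: THF, rt; precipitation with Et2O
Reagents that add atoms: none
Why: Menshutkin quaternisation; the sp3 quinuclidine nitrogen is much more nucleophilic than the quinoline nitrogen and the α-bromo ester is a very reactive SN2 partner, so the salt should separate cleanly.

Step 8
Reactants: 9 racemic sulfone; 13 N-(2-tert-butoxy-2-oxoethyl)-9-O-methylquinidinium or -quininium bromide (whichever series gives 17)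
Product: 17 tert-butyl (2R,3R)-trans-3-[3,5-bis(TBSO)phenyl]-6-(TBSO)-4-{2-[4-(TBSO)phenyl]ethyl}-2,3-dihydro-1-benzofuran-2-carboxylate, via ortho-quinone methide 14 (not isolated), via ammonium ylide 15 (not isolated), via betaine 16 (not isolated)
Conditions: 13 (1.5 equiv), dried Cs2CO3 (3 equiv), anhydrous CH2Cl2, 0 °C → rt
Reagents that add atoms: none
Why: Cs2CO3 deprotonates the phenol of 9, whose phenoxide expels p-toluenesulfinate in a 1,4-elimination to give the planar ortho-quinone methide 14, and it also deprotonates 13 to the ester-stabilised ylide 15, whose carbanion adds in conjugate fashion to the exocyclic methide carbon (C2–C3 bond) with rearomatisation of ring A to betaine 16. The phenoxide O1 of 16 then displaces the quinuclidinium group at C2 from the rear (O1–C2 bond), a 5-exo-tet SN2 closure of the dihydrofuran ring that sets 11 free. The closest known reaction type is exactly this asymmetric (4+1) annulation of in situ generated ortho-quinone methides with cinchona ammonium ylides carrying ester, amide or ketone groups, which gives trans-2-acyl-3-aryl-2,3-dihydrobenzofurans. C3 is set in the conjugate addition, where the chiral ammonium group on the ylide carbon differentiates the two faces of 14; the racemic centre of 9 is erased beforehand and plays no part. C2 results from the betaine conformer that keeps the ester away from ring C during backside closure (and from base equilibration of the α-ester centre), hence trans, but this centre is removed again in steps 9 and 11. The one selectivity the step needs is enantioface selectivity at C3, and the C4 phenethyl chain should secure a single reacting geometry of 14 by allylic strain, turning ring C towards the carbonyl oxygen, while the donor silyloxy group at C6 keeps 14 long-lived enough to be intercepted instead of dimerising.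

Step 9
Reactants: 17 trans 2-carboxylate; 18 (4-bromophenoxy)(tert-butyl)dimethylsilane
Product: 20 tert-butyl (2R,3R)-3-[3,5-bis(TBSO)phenyl]-6-(TBSO)-2-[4-(TBSO)phenyl]-4-{2-[4-(TBSO)phenyl]ethyl}-2,3-dihydro-1-benzofuran-2-carboxylate (ring B anti to ring C), via lithium enolate 19 (not isolated)
Conditions: LiN(SiMe3)2 (1.2 equiv), toluene, 0 °C; then 18 (1.5 equiv), Pd(OAc)2 (5 mol %), P(t-Bu)3 (10 mol %), rt → 50 °C
Reagents that add atoms: none
Why: Buchwald–Hartwig α-arylation of an ester enolate; 19 has no β-leaving group and C3–H is not acidified, so C3 should survive, while the bulky electron-rich phosphine drives reductive elimination from the arylpalladium enolate to the quaternary C2, with ring B expected on the face anti to ring C, although either C2 epimer serves because step 11 erases this centre.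

Step 10
Reactants: 20 C2-arylated tert-butyl ester
Product: 21 (2R,3R)-3-[3,5-bis(TBSO)phenyl]-6-(TBSO)-2-[4-(TBSO)phenyl]-4-{2-[4-(TBSO)phenyl]ethyl}-2,3-dihydro-1-benzofuran-2-carboxylic acid
Conditions: CF3CO2H/CH2Cl2 1:4, 0 °C
Reagents that add atoms: none
Why: Acidolysis of the tert-butyl ester with E1 loss of isobutene; aryl silyl ethers resist brief acid exposure, the carboxyl group disfavours ionisation of the C2–O1 bond, and C3 is not involved.

Step 11
Reactants: 21 C2-quaternary carboxylic acid
Product: 23 (2S,3R)-cis-3-[3,5-bis(TBSO)phenyl]-6-(TBSO)-2-[4-(TBSO)phenyl]-4-{2-[4-(TBSO)phenyl]ethyl}-2,3-dihydro-1-benzofuran, via C2 radical 22 (not isolated)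
Conditions: 9-mesityl-10-methylacridinium tetrafluoroborate (5 mol %), 2,4,6-triisopropylbenzenethiol (30 mol %), 2,6-lutidine (30 mol %), ClCH2CH2Cl, 450 nm LEDs, argon, 0 °C; stopped at full conversion
Reagents that add atoms: none
Why: Proposed new method: the lutidine-derived carboxylate is the most easily oxidised site, so single-electron transfer to the excited acridinium gives an acyloxy radical that loses CO2 to the planar α-oxy benzylic radical 22. Ring C on C3 is pushed pseudo-axial by the in-plane ring B and the C4 chain and covers one face of 22, so the hindered thiol should hand over hydrogen from the opposite face, which forces ring B cis to ring C (2S). The thiyl radical is then reduced by the acridinyl radical and reprotonated by 21. An arenethiol is chosen because its weak S–H bond makes the transfer fast and practically irreversible, so the kinetic cis product should not drift to trans. The closest known reaction type is the acridinium/thiol (or disulfide) hydrodecarboxylation of α-oxy and arylacetic acids, together with the anti rule for attack on cyclic radicals with a neighbouring substituent. New here is its use on a 2-aryl-2,3-dihydrobenzofuran-2-carboxylic acid to set a contra-thermodynamic cis-diaryl relation.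

Step 12
Reactants: 23 cis pentakis-TBS ether
Product: 24 (2S,3R)-3-(3,5-dihydroxyphenyl)-2-(4-hydroxyphenyl)-4-[2-(4-hydroxyphenyl)ethyl]-2,3-dihydro-1-benzofuran-6-ol (target)
Conditions: n-Bu4NF/AcOH 1:1 (6 equiv each, premixed), THF, 0 °C; pH 6 phosphate buffer work-up
Reagents that add atoms: none
Why: Fluoride desilylation of five aryl silyl ethers; the acetic acid buffer keeps the ring B phenol protonated, so ring opening to a para-quinone methide and epimerisation of C2 to the trans isomer should be avoided, as should acid-induced ionisation of C2–O1.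

## Compound list

1 | dihydroresveratrol, 5-[2-(4-hydroxyphenyl)ethyl]benzene-1,3-diol | Oc1ccc(CCc2cc(O)cc(O)c2)cc1 | starting material
2 | aryl(dimethyl)iminium chloride of the Vilsmeier step (not isolated) | C[N+](C)=Cc1c(O)cc(O)cc1CCc1ccc(O)cc1.[Cl-] | intermediate
3 | 2,4-dihydroxy-6-[2-(4-hydroxyphenyl)ethyl]benzaldehyde | O=Cc1c(O)cc(O)cc1CCc1ccc(O)cc1 | intermediate
4 | 4-(TBSO)-2-hydroxy-6-{2-[4-(TBSO)phenyl]ethyl}benzaldehyde | O=Cc1c(O)cc(O[Si](C)(C)C(C)(C)C)cc1CCc1ccc(O[Si](C)(C)C(C)(C)C)cc1 | intermediate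
5 | 5-bromoresorcinol | Oc1cc(O)cc(Br)c1 | starting material
6 | 1-bromo-3,5-bis(TBSO)benzene | CC(C)(C)[Si](C)(C)Oc1cc(Br)cc(O[Si](C)(C)C(C)(C)C)c1 | intermediate
7 | 3,5-bis(TBSO)phenyllithium (not isolated) | [Li]c1cc(O[Si](C)(C)C(C)(C)C)cc(O[Si](C)(C)C(C)(C)C)c1 | intermediate
8 | racemic benzhydrol | OC(c1cc(O[Si](C)(C)C(C)(C)C)cc(O[Si](C)(C)C(C)(C)C)c1)c1c(O)cc(O[Si](C)(C)C(C)(C)C)cc1CCc1ccc(O[Si](C)(C)C(C)(C)C)cc1 | intermediate
9 | racemic 2-[aryl(tosyl)methyl]phenol, quinone methide source | Cc1ccc(cc1)S(=O)(=O)C(c1cc(O[Si](C)(C)C(C)(C)C)cc(O[Si](C)(C)C(C)(C)C)c1)c1c(O)cc(O[Si](C)(C)C(C)(C)C)cc1CCc1ccc(O[Si](C)(C)C(C)(C)C)cc1 | intermediate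
10 | quinidine or quinine (configuration of the alkaloid not encoded in the SMILES of 10, 11, 13, 15 and 16) | COc1ccc2nccc(C(C3CC4CCN3CC4C=C)O)c2c1 | starting material
11 | 9-O-methylquinidine or 9-O-methylquinine | COc1ccc2nccc(C(C3CC4CCN3CC4C=C)OC)c2c1 | intermediate
12 | tert-butyl bromoacetate | CC(C)(C)OC(=O)CBr | starting material
13 | N-(2-tert-butoxy-2-oxoethyl)-9-O-methylquinidinium or -quininium bromide | [Br-].COc1ccc2nccc(C(C3CC4CC[N+]3(CC(=O)OC(C)(C)C)CC4C=C)OC)c2c1 | intermediate
14 | ortho-quinone methide, alkene geometry not assigned (not isolated) | O=C1C=C(O[Si](C)(C)C(C)(C)C)C=C(CCc2ccc(O[Si](C)(C)C(C)(C)C)cc2)C1=Cc1cc(O[Si](C)(C)C(C)(C)C)cc(O[Si](C)(C)C(C)(C)C)c1 | intermediate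
15 | ammonium ylide of 13 (not isolated) | COc1ccc2nccc(C(C3CC4CC[N+]3([CH-]C(=O)OC(C)(C)C)CC4C=C)OC)c2c1 | intermediate
16 | ammonium phenoxide betaine (not isolated) | COc1ccc2nccc(C(C3CC4CC[N+]3([C@H](C(=O)OC(C)(C)C)[C@H](c5cc(O[Si](C)(C)C(C)(C)C)cc(O[Si](C)(C)C(C)(C)C)c5)c5c([O-])cc(O[Si](C)(C)C(C)(C)C)cc5CCc5ccc(O[Si](C)(C)C(C)(C)C)cc5)CC4C=C)OC)c2c1 | intermediate
17 | tert-butyl (2R,3R)-trans-3-aryl-2,3-dihydrobenzofuran-2-carboxylate | CC(C)(C)[Si](C)(C)Oc1ccc(CCc2cc(O[Si](C)(C)C(C)(C)C)cc3c2[C@@H](c2cc(O[Si](C)(C)C(C)(C)C)cc(O[Si](C)(C)C(C)(C)C)c2)[C@H](C(=O)OC(C)(C)C)O3)cc1 | intermediate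
18 | (4-bromophenoxy)(tert-butyl)dimethylsilane | CC(C)(C)[Si](C)(C)Oc1ccc(Br)cc1 | starting material
19 | lithium enolate of 17 (not isolated) | CC(C)(C)[Si](C)(C)Oc1ccc(CCc2cc(O[Si](C)(C)C(C)(C)C)cc3c2[C@@H](c2cc(O[Si](C)(C)C(C)(C)C)cc(O[Si](C)(C)C(C)(C)C)c2)C(=C([O-])OC(C)(C)C)O3)cc1.[Li+] | intermediate
20 | (2R,3R) C2-arylated tert-butyl ester, ring B anti to ring C | CC(C)(C)[Si](C)(C)Oc1ccc(CCc2cc(O[Si](C)(C)C(C)(C)C)cc3c2[C@@H](c2cc(O[Si](C)(C)C(C)(C)C)cc(O[Si](C)(C)C(C)(C)C)c2)[C@](C(=O)OC(C)(C)C)(c2ccc(O[Si](C)(C)C(C)(C)C)cc2)O3)cc1 | intermediate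
21 | (2R,3R) C2-quaternary carboxylic acid | CC(C)(C)[Si](C)(C)Oc1ccc(CCc2cc(O[Si](C)(C)C(C)(C)C)cc3c2[C@@H](c2cc(O[Si](C)(C)C(C)(C)C)cc(O[Si](C)(C)C(C)(C)C)c2)[C@](C(=O)O)(c2ccc(O[Si](C)(C)C(C)(C)C)cc2)O3)cc1 | intermediate
22 | planar α-oxy benzylic C2 radical (not isolated) | CC(C)(C)[Si](C)(C)Oc1ccc(CCc2cc(O[Si](C)(C)C(C)(C)C)cc3c2[C@@H](c2cc(O[Si](C)(C)C(C)(C)C)cc(O[Si](C)(C)C(C)(C)C)c2)[C](c2ccc(O[Si](C)(C)C(C)(C)C)cc2)O3)cc1 | intermediate
23 | (2S,3R)-cis pentakis-TBS ether of the target | CC(C)(C)[Si](C)(C)Oc1ccc(CCc2cc(O[Si](C)(C)C(C)(C)C)cc3c2[C@@H](c2cc(O[Si](C)(C)C(C)(C)C)cc(O[Si](C)(C)C(C)(C)C)c2)[C@@H](c2ccc(O[Si](C)(C)C(C)(C)C)cc2)O3)cc1 | intermediate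
24 | CNP0174555.1, (2S,3R)-cis | Oc1ccc(CCc2cc(O)cc3c2[C@@H](c2cc(O)cc(O)c2)[C@@H](c2ccc(O)cc2)O3)cc1 | target

## Step count and risks

Total step count: 12. Longest linear sequence: 9 steps (1, 2, 4, 5, 8, 9, 10, 11, 12).

**Step 11.**
- What may go wrong:
  - The facial bias in the hydrogen-atom transfer may be too small.
  - The cis relation may erode if the excited acridinium re-oxidises the electron-rich product, with loss of a benzylic proton from the arene radical cation.
  - The radical may be over-oxidised to the oxocarbenium ion, followed by aromatisation.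
- Fallback: Barton reductive decarboxylation, a known chain process that needs no photooxidant and runs at low temperature with a large excess of donor.
- It sets out from 21. Coupling with 1-hydroxypyridine-2(1H)-thione (DCC, CH2Cl2, 0 °C, dark) gives the thiohydroxamate ester F1.
- Visible-light photolysis of F1 in toluene at −40 °C with excess 2,4,6-triisopropylbenzenethiol should give the same anti hydrogen delivery. The route is rejoined at 23.

**Step 9.**
- What may go wrong:
  - Reductive elimination at the crowded, fully substituted C2 may be slow.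
  - Syn β-hydride elimination from the C-bound palladium enolate may occur, with aromatisation of the heterocycle and loss of C3.
  - The aryl bromide may be aminated by the silylamide.
- Fallback: metal-free SNAr arylation followed by adjustment of the para substituent.
- It sets out from 17. KN(SiMe3)2 (THF, −78 °C) gives the potassium enolate F2.
- 1-Fluoro-4-nitrobenzene (−78 → 0 °C) converts F2 into the 2-(4-nitrophenyl) ester F3.
- Hydrogenation (H2, 1 atm, Pd/C, EtOAc) gives the 2-(4-aminophenyl) ester F4.
- Sandmeyer-type borylation (t-BuONO, B2pin2, MeCN, rt) gives the arylboronic pinacol ester F5.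
- Buffered oxidation (H2O2, pH 7 phosphate, THF, 0 °C) gives the 2-(4-hydroxyphenyl) ester F6.
- Silylation (TBSCl, imidazole, DMF) rejoins the route at 20.

**Step 8.**
- What may go wrong:
  - Enantioface selectivity may be low if both alkene geometries of the crowded quinone methide react.
  - Addition to the hindered methide carbon may be slow enough for the bulky ylide to decay.
  - Aryl silyl ethers may be partly lost to the carbonate.
- Fallback: racemic annulation with a small achiral ylide, then resolution.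
- It sets out from 12 and 9. Trimethylamine and 12 (THF, rt) give (2-tert-butoxy-2-oxoethyl)trimethylammonium bromide F7.
- With 9 and Cs2CO3 in CH2Cl2, F7 forms the trimethylammonium ylide F8, which closes onto 14 to give the racemic trans ester, that is 17 together with its (2S,3S) enantiomer F9.
- Preparative chromatography on a chiral stationary phase removes F9, and the route is rejoined at 17.

## Further compounds

F1 | step 11 | thiohydroxamate (Barton) ester of 21 | CC(C)(C)[Si](C)(C)Oc1ccc(CCc2cc(O[Si](C)(C)C(C)(C)C)cc3c2[C@@H](c2cc(O[Si](C)(C)C(C)(C)C)cc(O[Si](C)(C)C(C)(C)C)c2)[C@](C(=O)ON2C=CC=CC2=S)(c2ccc(O[Si](C)(C)C(C)(C)C)cc2)O3)cc1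
F2 | step 9 | potassium enolate of 17 | CC(C)(C)[Si](C)(C)Oc1ccc(CCc2cc(O[Si](C)(C)C(C)(C)C)cc3c2[C@@H](c2cc(O[Si](C)(C)C(C)(C)C)cc(O[Si](C)(C)C(C)(C)C)c2)C(=C([O-])OC(C)(C)C)O3)cc1.[K+]
F3 | step 9 | (2R,3R) 2-(4-nitrophenyl) tert-butyl ester | CC(C)(C)[Si](C)(C)Oc1ccc(CCc2cc(O[Si](C)(C)C(C)(C)C)cc3c2[C@@H](c2cc(O[Si](C)(C)C(C)(C)C)cc(O[Si](C)(C)C(C)(C)C)c2)[C@](C(=O)OC(C)(C)C)(c2ccc([N+](=O)[O-])cc2)O3)cc1
F4 | step 9 | (2R,3R) 2-(4-aminophenyl) tert-butyl ester | CC(C)(C)[Si](C)(C)Oc1ccc(CCc2cc(O[Si](C)(C)C(C)(C)C)cc3c2[C@@H](c2cc(O[Si](C)(C)C(C)(C)C)cc(O[Si](C)(C)C(C)(C)C)c2)[C@](C(=O)OC(C)(C)C)(c2ccc(N)cc2)O3)cc1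
F5 | step 9 | (2R,3R) 2-[4-(pinacolatoboryl)phenyl] tert-butyl ester | CC(C)(C)[Si](C)(C)Oc1ccc(CCc2cc(O[Si](C)(C)C(C)(C)C)cc3c2[C@@H](c2cc(O[Si](C)(C)C(C)(C)C)cc(O[Si](C)(C)C(C)(C)C)c2)[C@](C(=O)OC(C)(C)C)(c2ccc(B4OC(C)(C)C(C)(C)O4)cc2)O3)cc1
F6 | step 9 | (2R,3R) 2-(4-hydroxyphenyl) tert-butyl ester | CC(C)(C)[Si](C)(C)Oc1ccc(CCc2cc(O[Si](C)(C)C(C)(C)C)cc3c2[C@@H](c2cc(O[Si](C)(C)C(C)(C)C)cc(O[Si](C)(C)C(C)(C)C)c2)[C@](C(=O)OC(C)(C)C)(c2ccc(O)cc2)O3)cc1
F7 | step 8 | (2-tert-butoxy-2-oxoethyl)trimethylammonium bromide | C[N+](C)(C)CC(=O)OC(C)(C)C.[Br-]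
F8 | step 8 | trimethylammonium ylide of F7 | C[N+](C)(C)[CH-]C(=O)OC(C)(C)C
F9 | step 8 | (2S,3S) enantiomer of 17 | CC(C)(C)[Si](C)(C)Oc1ccc(CCc2cc(O[Si](C)(C)C(C)(C)C)cc3c2[C@H](c2cc(O[Si](C)(C)C(C)(C)C)cc(O[Si](C)(C)C(C)(C)C)c2)[C@@H](C(=O)OC(C)(C)C)O3)cc1
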